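Tuesday's flask ends with left-handed substrate at 1.3%, and I start from that leftover. In the proposed steps, free catalyst and partner turn each substrate into its product, one partner per turnover.

| flask | left-handed substrate | right-handed substrate | partner | precatalyst | temperature | remark | time |
|---|---|---|---|---|---|---|---|
| Tuesday's | 0.50 M | 0.50 M | 1.5 equiv | 8.6 mol% | 55 °C | run made earlier |  |
| Friday's | 0.50 M | 0.50 M | 6 equiv | 8.6 mol% | 66 °C | run made earlier |  |
| Thursday's | 0.25 M | 0.25 M | 3 equiv | 8.6 mol% | 55 °C | run made earlier |  |
| alpha | 0.50 M | 0.50 M | 3.00 equiv | 8.6 mol% | 50 °C |  | 4.0 min |
| beta | 0.50 M | 0.50 M | 3.00 equiv | 8.6 mol% | 70 °C |  | 4.0 min |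

Tuesday's run (percent of the left-handed substrate and right-handed substrate together charged)

| time / min | left-handed product / % | left-handed substrate / % |
|---|---|---|
| 0.250 | 5.0 | 45.3 |
| 0.833 | 25.0 | 24.7 |
| 1.33 | 36.1 | 13.6 |
| 2.00 | 42.7 | 7.4 |
| 3.00 | 46.7 | 3.2 |
| 4.00 | 48.4 | 1.3 |

Friday's run (percent of the left-handed substrate and right-handed substrate together charged)

| time / s | left-handed product / % | left-handed substrate / % |
|---|---|---|
| 10.0 | 37.6 | 12.2 |
| 15.0 | 45.6 | 4.1 |
| 25.0 | 49.3 | 0.6 |
| 40.0 | 49.7 | 0 |
| 60.0 | 49.8 | 0 |
| 120 | 50.1 | 0.8 |

Thursday's run (percent of the left-handed substrate and right-handed substrate together charged)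

| time / min | left-handed product / % | left-handed substrate / % |
|---|---|---|
| 0.833 | 17.6 | 32.4 |
| 1.50 | 32.3 | 17.8 |
| 2.50 | 42.3 | 7.1 |
| 3.00 | 45.3 | 4.5 |
| 4.00 | 47.5 | 2.1 |

(scatter of a reading: 0.3 percentage points)

- free catalyst is single-handed; left-handed substrate and right-handed substrate are mirror images of each other, charged as a racemate, each of them at the stated concentration
- what was read earlier has a scatter of 0.3 percentage points, one standard deviation
- steps that have been proposed: partner + free catalyst + left-handed substrate -> free catalyst + left-handed product; partner + free catalyst + right-handed substrate -> free catalyst + right-handed product; partner + precatalyst -> free catalyst + spent reagent; partner + free catalyst -> spent catalyst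

- the best flask by amount of left-handed product, in percent of the left-handed substrate and right-handed substrate together charged; "all alike" if 1.5 percentage points covers them all (alpha / beta / all alike)
- amount of left-handed product at the end, in percent of the left-handed substrate and right-handed substrate together charged, alpha
- amount of left-handed product at the end, in percent of the left-handed substrate and right-handed substrate together charged, beta

I carry the pay rate, 50.0% per equivalent: the left-handed product, in percent of both substrates charged, that one equivalent of partner pays for. Alpha's and beta's partner could pay for 150%, but left-handed substrate is 50.0% of the charge, so 50.0% is my upper bound, and this substrate is the limiting reagent.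

My lower side is an estimate and no proved bound, since alpha's bath is colder than Tuesday's while its partner charge is larger. Tuesday's last stretch reads the leftover falling at 0.901 /min. Held over 4.0 min from a start of 50.0%, that rate leaves 1.36%, so alpha gets about 48.6%. Now I put this answer back in. The bill costs about one equivalent, leaving alpha near 1.00 M of partner, against 0.274 M in Tuesday's stretch. Friday's hotter flask read 13.1 /min on about 2.58 M of partner, 1.54 times Tuesday's rate per partner, and I divide by that whole factor for alpha's colder bath. This gives 2.13 /min and a leftover of 0.0101%, provided alpha's catalyst lasts as Tuesday's did. Beta pays the same bill, and Friday's flask read 49.3% at 25.0 s.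

The forecast gives 49.8% for alpha and 49.9% for beta, all alike: “Four minutes is then many half-lives for both flasks”. Its alpha figure lies inside my first bracket, just below my tightened one.

Alpha ends at 50.0% and beta at 50.0%, all alike.

    partner + free catalyst + left-handed substrate → free catalyst + left-handed product (k = 7.80 /M²/s, Ea = 36.0 kJ/mol)
    partner + free catalyst + right-handed substrate → free catalyst + right-handed product (k = 0.0720 /M²/s, Ea = 35.0 kJ/mol)
    partner + precatalyst → free catalyst + spent reagent (k = 0.00320 /M/s, Ea = 61.0 kJ/mol)
    partner + free catalyst → spent catalyst (k = 0.0150 /M/s, Ea = 67.0 kJ/mol)
    (constants at 50 °C)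

In alpha the making of left-handed product ran while left-handed substrate lasted, 0.458% at 2.00 min, and partner stands at 61% of its charge at 4.00 min, against the 66.7% of my reckoning. In beta half of the same step's turnover up to 4.00 min was done by 0.181 min, and spent catalyst grew to 91.9% of the catalyst charged at 4.00 min. Beta's neighbour with 0.750 equiv of partner shows what would make the forecast wrong: that charge pays for 37.5%, partner falls to 1.8% of its charge, and left-handed product ends at 34.9%.

The earlier runs and the new flask were generated by integration with constants of no real substance.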